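**Plan**

- Numbering used here: lactone C1(=O)–C2(Me)=C3–C4, exocyclic C5, stereocentre C6, C7, diene C8=C9–C10(Me)=C11, C12–C13, then furan A (O1, C2 carrying the CH2 bridge to C3 of furan B, C4 carrying C13).
- Retrosynthetic cuts, in order: C4=C5 and C4–C5 (dehydration, vinylogous aldol); C7–C8 (Negishi); C8=C9 (Takai) and C10=C11 (cross-metathesis); O1–C2 of furan A (enynol cycloisomerisation); the alkene–alkyne bond (Sonogashira); the C2 branch and the C–I bond of an iodoallylic alcohol (carbomagnesiation).
- Enabling feature: furan A is 2,4-disubstituted and its C2 substituent is an sp3 CH2 bonded to furan B. This is the imprint left when the hydroxyl oxygen of a (Z)-2-en-4-yn-1-ol adds to its aryl-capped alkyne and the new ring aromatises.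
- Forward: furan B is bought as furan-3-carbaldehyde; ring A is closed in step 4; the chain is then grown outward (enal, dienyl iodide, C5–C7 unit); the lactone ring, bought as 3-methylfuran-2(5H)-one, is attached last.
- Stereochemistry: C6 (S) comes from methyl (2S)-3-hydroxy-2-methylpropanoate; 10E from the metathesis, 8E from the Takai reaction; the E enol-lactone alkene from an unlike aldol adduct followed by anti-elimination.

Key step: step 4

Assumption: the SMILES is read as the E enol lactone (side chain trans to the ring oxygen, cis to C3) with an (S)-configured C6, and but-3-en-1-ylmagnesium bromide is used as the commercial THF solution.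

**Route**

Step 1
Reactants: 1 prop-2-yn-1-ol; 2 but-3-en-1-ylmagnesium bromide
Product: 4 (2Z)-2-(but-3-en-1-yl)-3-iodoprop-2-en-1-ol, via cyclic alkenylmagnesium alkoxide 3 (not isolated)
Conditions: CuI (10 mol %), THF/Et2O, −10 °C to rt; then I2, THF, −40 to 0 °C; aq. NH4Cl
Reagents that add atoms: iodine, II
Why: Copper-catalysed anti-carbomagnesiation of a propargylic alcohol, in which the magnesium alkoxide delivers the butenyl group to C2 and holds the metal on C3 cis to the CH2O group in the five-membered chelate 3, so that iodinolysis with retention should give the Z iodoalkene.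

Step 2
Reactants: 5 furan-3-carbaldehyde
Product: 6 3-ethynylfuran
Conditions: dimethyl (1-diazo-2-oxopropyl)phosphonate, K2CO3, MeOH, 0 °C to rt; product kept as an ethereal solution
Reagents that add atoms: dimethyl (1-diazo-2-oxopropyl)phosphonate, COP(=O)(OC)C(=[N+]=[N-])C(C)=O
Why: Ohira–Bestmann homologation converts the non-enolisable heteroaryl aldehyde into the terminal alkyne under mild carbonate conditions that the furan tolerates.

Step 3
Reactants: 4 (2Z)-2-(but-3-en-1-yl)-3-iodoprop-2-en-1-ol; 6 3-ethynylfuran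
Product: 7 (2Z)-2-(but-3-en-1-yl)-5-(furan-3-yl)pent-2-en-4-yn-1-ol
Conditions: Pd(PPh3)2Cl2 (2 mol %), CuI (4 mol %), Et3N, THF, rt
Reagents that add atoms: none
Why: Sonogashira coupling of an alkenyl iodide with a terminal alkyne proceeds with retention of the alkene geometry and tolerates the free allylic alcohol and the remote terminal alkene.

Step 4
Reactants: 7 (2Z)-2-(but-3-en-1-yl)-5-(furan-3-yl)pent-2-en-4-yn-1-ol
Product: 9 4-(but-3-en-1-yl)-2-(furan-3-ylmethyl)furan, via furylmethylidene dihydrofuran 8 (not isolated)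
Conditions: PdI2 (2 mol %), KI (4 mol %), DMA, 60–80 °C, N2
Reagents that add atoms: none
Why: K2PdI4 formed from PdI2 and KI coordinates the alkyne of 7, the hydroxymethyl oxygen adds anti to the proximal alkyne carbon, and protonolysis of the alkenyl–palladium bond (divalent palladium throughout) releases the (Z)-2-ylidene-2,5-dihydrofuran 8. A hydrogen shift driven by the gain of aromaticity then converts 8 into furan A and leaves the former alkyne terminus as the CH2 link to furan B. The closest known reaction type is the palladium- or gold-catalysed cycloisomerisation of (Z)-2-en-4-yn-1-ols to furans, which covers aryl-capped alkynes that end up as 2-benzylfurans. Ring A closes in the 5-exo-dig mode by forming the O1–C2 bond, and no stereocentre is created. The step needs 5-exo rather than 6-endo closure, which the cis placement of CH2OH and alkyne across the trisubstituted alkene secures by putting the oxygen within reach of the proximal alkyne carbon only; it also needs furan B and the terminal alkene to survive, which the neutral, iodide-saturated catalyst without acid or hydride source should allow. Because the C2 substituent of the enynol becomes the C4 substituent of the ring and the alkyne terminus becomes the C2 side chain, the substitution pattern is fixed before the ring exists.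

Step 5
Reactants: 9 4-(but-3-en-1-yl)-2-(furan-3-ylmethyl)furan
Product: 10 (2E)-5-[5-(furan-3-ylmethyl)furan-3-yl]-2-methylpent-2-enal
Conditions: methacrolein (10 equiv), second-generation Grubbs catalyst (H2IMes)(PCy3)Cl2Ru=CHPh (5 mol %), CH2Cl2, 40 °C
Reagents that add atoms: methacrolein, CC(=C)C=O
Why: Olefin cross-metathesis of a monosubstituted alkene with excess methacrolein should favour the cross product, and the trisubstituted enal is expected as the thermodynamically preferred E isomer, while the furans do not engage the ruthenium carbene.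

Step 6
Reactants: 10 (2E)-5-[5-(furan-3-ylmethyl)furan-3-yl]-2-methylpent-2-enal
Product: 11 2-(furan-3-ylmethyl)-4-[(3E,5E)-6-iodo-4-methylhexa-3,5-dien-1-yl]furan
Conditions: CrCl2 (6 equiv), CHI3 (2 equiv), THF/1,4-dioxane, 0 °C to rt, dark
Reagents that add atoms: iodoform, IC(I)I
Why: Takai olefination, in which the gem-dichromium species from iodoform adds to the enal and eliminates to the E iodoalkene under conditions neutral enough for both furans.

Step 7
Reactants: 12 methyl (2S)-3-hydroxy-2-methylpropanoate
Product: 13 methyl (2R)-3-iodo-2-methylpropanoate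
Conditions: PPh3, I2, imidazole, CH2Cl2, 0 °C to rt
Reagents that add atoms: iodine, II
Why: Appel-type iodination is an SN2 displacement at the primary CH2 group and leaves the adjacent stereocentre untouched (the descriptor changes only through priority).

Step 8
Reactants: 13 methyl (2R)-3-iodo-2-methylpropanoate; 11 2-(furan-3-ylmethyl)-4-[(3E,5E)-6-iodo-4-methylhexa-3,5-dien-1-yl]furan
Product: 15 methyl (2S,4E,6E)-9-[5-(furan-3-ylmethyl)furan-3-yl]-2,6-dimethylnona-4,6-dienoate, via alkylzinc iodide 14 (not isolated)
Conditions: Zn dust (activated by TMSCl and 1,2-dibromoethane), DMF, rt; then 11, Pd2(dba)3 (2.5 mol %), P(o-tol)3 (10 mol %), DMF, rt, dark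
Reagents that add atoms: none
Why: Zinc insertion gives a configurationally stable β-zincio ester that undergoes Negishi sp3–sp2 coupling at zerovalent palladium with retention of both alkene geometries, and the stereocentre is neither the metal-bearing carbon nor exposed to base.

Step 9
Reactants: 15 methyl (2S,4E,6E)-9-[5-(furan-3-ylmethyl)furan-3-yl]-2,6-dimethylnona-4,6-dienoate
Product: 16 (2S,4E,6E)-9-[5-(furan-3-ylmethyl)furan-3-yl]-2,6-dimethylnona-4,6-dienal
Conditions: i-Bu2AlH (1.1 equiv), CH2Cl2, −78 °C; MeOH, then aq. potassium sodium tartrate; used at once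
Reagents that add atoms: none
Why: Partial reduction of a methyl ester with i-Bu2AlH at −78 °C stops at the aluminium hemiacetal, which releases the α-branched aldehyde on work-up, and immediate use should prevent epimerisation at C6.

Step 10
Reactants: 17 3-methylfuran-2(5H)-one
Product: 18 trimethyl[(3-methylfuran-2-yl)oxy]silane
Conditions: Et3N, TMSOTf, Et2O, 0 °C; distilled
Reagents that add atoms: trimethylsilyl trifluoromethanesulfonate, C[Si](C)(C)OS(=O)(=O)C(F)(F)F
Why: Soft enolisation and O-silylation aromatise the butenolide to the 2-silyloxyfuran, the standard vinylogous ester enolate equivalent.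

Step 11
Reactants: 16 (2S,4E,6E)-9-[5-(furan-3-ylmethyl)furan-3-yl]-2,6-dimethylnona-4,6-dienal; 18 trimethyl[(3-methylfuran-2-yl)oxy]silane
Product: 20 (5S)-5-[(1R,2S,4E,6E)-9-[5-(furan-3-ylmethyl)furan-3-yl]-1-hydroxy-2,6-dimethylnona-4,6-dien-1-yl]-3-methylfuran-2(5H)-one, via trimethylsilyl ether 19 (not isolated)
Conditions: 18 (1.5 equiv), TBAF (10 mol %), THF, −78 °C; then aq. citric acid, MeOH, 0 °C
Reagents that add atoms: none
Why: Fluoride-triggered vinylogous Mukaiyama aldol addition, in which the free furanolate reacts through its γ-carbon via an open transition state that is expected to favour the unlike (erythro) relation between ring carbon and carbinol carbon (the opposite of the Lewis acid variant), with Felkin–Anh induction from C6 setting the carbinol centre; either unlike adduct gives the same alkene in step 12, so only the ring/carbinol relation matters.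

Step 12
Reactants: 20 (5S)-5-[(1R,2S,4E,6E)-9-[5-(furan-3-ylmethyl)furan-3-yl]-1-hydroxy-2,6-dimethylnona-4,6-dien-1-yl]-3-methylfuran-2(5H)-one
Product: 21 (5E)-5-[(2S,4E,6E)-9-[5-(furan-3-ylmethyl)furan-3-yl]-2,6-dimethylnona-4,6-dien-1-ylidene]-3-methylfuran-2(5H)-one
Conditions: PPh3, DIAD (premixed at 0 °C), THF, then 20, 0 °C to rt, dark
Reagents that add atoms: none
Why: Mitsunobu-type dehydration, in which the oxyphosphonium group and the acidic ring hydrogen leave in an anti-periplanar E2 process that transcribes the unlike configuration of 20 into the E enol-lactone alkene and removes both temporary stereocentres, while premixing the reagents keeps free azodicarboxylate away from the diene.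

**Compound list**

1 | prop-2-yn-1-ol | C#CCO | starting material
2 | but-3-en-1-ylmagnesium bromide | C=CCC[Mg]Br | starting material
3 | 4-(but-3-en-1-yl)-2,5-dihydro-1,2-oxamagnesole (cyclic alkenylmagnesium alkoxide) | C=CCCC1=C[Mg]OC1 | intermediate (not isolated)
4 | (2Z)-2-(but-3-en-1-yl)-3-iodoprop-2-en-1-ol | OC/C(CCC=C)=C\I | intermediate
5 | furan-3-carbaldehyde | O=Cc1ccoc1 | starting material
6 | 3-ethynylfuran | C#Cc1ccoc1 | intermediate
7 | (2Z)-2-(but-3-en-1-yl)-5-(furan-3-yl)pent-2-en-4-yn-1-ol | OC/C(CCC=C)=C\C#Cc1ccoc1 | intermediate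
8 | (2Z)-4-(but-3-en-1-yl)-2-(furan-3-ylmethylidene)-2,5-dihydrofuran | C=CCCC1=C/C(=C/c2ccoc2)OC1 | intermediate (not isolated)
9 | 4-(but-3-en-1-yl)-2-(furan-3-ylmethyl)furan | C=CCCc1coc(Cc2ccoc2)c1 | intermediate
10 | (2E)-5-[5-(furan-3-ylmethyl)furan-3-yl]-2-methylpent-2-enal | O=C/C(C)=C/CCc1coc(Cc2ccoc2)c1 | intermediate
11 | 2-(furan-3-ylmethyl)-4-[(3E,5E)-6-iodo-4-methylhexa-3,5-dien-1-yl]furan | I/C=C/C(C)=C/CCc1coc(Cc2ccoc2)c1 | intermediate
12 | methyl (2S)-3-hydroxy-2-methylpropanoate | COC(=O)[C@@H](C)CO | starting material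
13 | methyl (2R)-3-iodo-2-methylpropanoate | COC(=O)[C@@H](C)CI | intermediate
14 | iodo[(2R)-3-methoxy-2-methyl-3-oxopropyl]zinc | COC(=O)[C@@H](C)C[Zn]I | intermediate (not isolated)
15 | methyl (2S,4E,6E)-9-[5-(furan-3-ylmethyl)furan-3-yl]-2,6-dimethylnona-4,6-dienoate | COC(=O)[C@@H](C)C/C=C/C(C)=C/CCc1coc(Cc2ccoc2)c1 | intermediate
16 | (2S,4E,6E)-9-[5-(furan-3-ylmethyl)furan-3-yl]-2,6-dimethylnona-4,6-dienal | O=C[C@@H](C)C/C=C/C(C)=C/CCc1coc(Cc2ccoc2)c1 | intermediate
17 | 3-methylfuran-2(5H)-one | CC1=CCOC1=O | starting material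
18 | trimethyl[(3-methylfuran-2-yl)oxy]silane | Cc1ccoc1O[Si](C)(C)C | intermediate
19 | (5S)-5-[(1R,2S,4E,6E)-9-[5-(furan-3-ylmethyl)furan-3-yl]-2,6-dimethyl-1-[(trimethylsilyl)oxy]nona-4,6-dien-1-yl]-3-methylfuran-2(5H)-one | CC1=C[C@@H]([C@H](O[Si](C)(C)C)[C@@H](C)C/C=C/C(C)=C/CCc2coc(Cc3ccoc3)c2)OC1=O | intermediate (not isolated)
20 | (5S)-5-[(1R,2S,4E,6E)-9-[5-(furan-3-ylmethyl)furan-3-yl]-1-hydroxy-2,6-dimethylnona-4,6-dien-1-yl]-3-methylfuran-2(5H)-one | CC1=C[C@@H]([C@H](O)[C@@H](C)C/C=C/C(C)=C/CCc2coc(Cc3ccoc3)c2)OC1=O | intermediate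
21 | (5E)-5-[(2S,4E,6E)-9-[5-(furan-3-ylmethyl)furan-3-yl]-2,6-dimethylnona-4,6-dien-1-ylidene]-3-methylfuran-2(5H)-one | CC1=C/C(=C\[C@@H](C)C/C=C/C(C)=C/CCc2coc(Cc3ccoc3)c2)OC1=O | target

**Step count**

Total steps: 12. Longest linear sequence: 9 steps (steps 1, 3, 4, 5, 6, 8, 9, 11, 12, from prop-2-yn-1-ol 1).

**Steps most likely to fail**

Step 11. The fluoride-triggered addition may show poor simple diastereoselectivity, so that like and unlike adducts form together and step 12 turns them into a mixture of alkene isomers. The basic furanolate may also epimerise the aldehyde at C6.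

Step 6. The chromium-mediated iodo-olefination may give incomplete E selectivity, and the light-sensitive dienyl iodide may decompose during purification. The fallback sets out from enal 10 and fixes the geometry by hydrometalation. Me3SiC(Li)N2 (from Me3SiCHN2 and LiN(i-Pr)2, THF, −78 °C to rt, Colvin rearrangement) should give the enyne 2-(furan-3-ylmethyl)-4-[(3E)-4-methylhex-3-en-5-yn-1-yl]furan F1. Syn-hydrozirconation of the terminal alkyne with Cp2Zr(H)Cl in THF gives chlorobis(cyclopentadienyl)[(1E,3E)-6-[5-(furan-3-ylmethyl)furan-3-yl]-3-methylhexa-1,3-dien-1-yl]zirconium F2. Iodinolysis with I2 at 0 °C, with retention, returns the route to dienyl iodide 11.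

Step 4. The terminal double bond of the butenyl chain may migrate under the palladium catalyst at the temperature the heteroaryl-capped alkyne needs, and aromatisation of the ylidene intermediate may stall. The fallback sets out from prop-2-yn-1-ol 1 and carries the chain as a silyl ether, so that the closure can be run hotter or with (Ph3P)AuCl/AgOTf without an alkene at risk.
- [3-(tert-Butyldimethylsilyloxy)propyl]magnesium bromide F3 is made from commercial (3-bromopropoxy)(tert-butyl)dimethylsilane and Mg.
- Its CuI-catalysed addition to 1 gives the chelated alkenylmagnesium alkoxide 4-[3-(tert-butyldimethylsilyloxy)propyl]-2,5-dihydro-1,2-oxamagnesole F4, and iodinolysis gives (2Z)-2-[3-(tert-butyldimethylsilyloxy)propyl]-3-iodoprop-2-en-1-ol F5.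
- Sonogashira coupling with 6 gives (2Z)-2-[3-(tert-butyldimethylsilyloxy)propyl]-5-(furan-3-yl)pent-2-en-4-yn-1-ol F6.
- The cycloisomerisation passes through tert-butyl{3-[(5Z)-5-(furan-3-ylmethylidene)-2,5-dihydrofuran-3-yl]propoxy}dimethylsilane F7 to tert-butyl{3-[5-(furan-3-ylmethyl)furan-3-yl]propoxy}dimethylsilane F8.
- TBAF in THF gives 3-[5-(furan-3-ylmethyl)furan-3-yl]propan-1-ol F9, and Dess–Martin periodinane buffered with NaHCO3 gives 3-[5-(furan-3-ylmethyl)furan-3-yl]propanal F10.
- Wittig olefination with 2-(triphenylphosphoranylidene)propanal in toluene at 80 °C returns the route to the E enal 10.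

Further compounds
F1 | step 6 | 2-(furan-3-ylmethyl)-4-[(3E)-4-methylhex-3-en-5-yn-1-yl]furan | C#C/C(C)=C/CCc1coc(Cc2ccoc2)c1
F2 | step 6 | chlorobis(cyclopentadienyl)[(1E,3E)-6-[5-(furan-3-ylmethyl)furan-3-yl]-3-methylhexa-1,3-dien-1-yl]zirconium | Cl[Zr](/C=C/C(C)=C/CCc1coc(Cc2ccoc2)c1)(C1C=CC=C1)C1C=CC=C1
F3 | step 4 | [3-(tert-butyldimethylsilyloxy)propyl]magnesium bromide | CC(C)(C)[Si](C)(C)OCCC[Mg]Br
F4 | step 4 | 4-[3-(tert-butyldimethylsilyloxy)propyl]-2,5-dihydro-1,2-oxamagnesole | CC(C)(C)[Si](C)(C)OCCCC1=C[Mg]OC1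
F5 | step 4 | (2Z)-2-[3-(tert-butyldimethylsilyloxy)propyl]-3-iodoprop-2-en-1-ol | OC/C(CCCO[Si](C)(C)C(C)(C)C)=C\I
F6 | step 4 | (2Z)-2-[3-(tert-butyldimethylsilyloxy)propyl]-5-(furan-3-yl)pent-2-en-4-yn-1-ol | OC/C(CCCO[Si](C)(C)C(C)(C)C)=C\C#Cc1ccoc1
F7 | step 4 | tert-butyl{3-[(5Z)-5-(furan-3-ylmethylidene)-2,5-dihydrofuran-3-yl]propoxy}dimethylsilane | CC(C)(C)[Si](C)(C)OCCCC1=C/C(=C/c2ccoc2)OC1
F8 | step 4 | tert-butyl{3-[5-(furan-3-ylmethyl)furan-3-yl]propoxy}dimethylsilane | CC(C)(C)[Si](C)(C)OCCCc1coc(Cc2ccoc2)c1
F9 | step 4 | 3-[5-(furan-3-ylmethyl)furan-3-yl]propan-1-ol | OCCCc1coc(Cc2ccoc2)c1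
F10 | step 4 | 3-[5-(furan-3-ylmethyl)furan-3-yl]propanal | O=CCCc1coc(Cc2ccoc2)c1
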